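The ratio of D to Z charged in the oak flask is 0.950, so D is charged a little short of Z, and a decision is due at 30 h: wait, add D, add Z, or take out E.

| flask | Z | D | remark | time |
|---|---|---|---|---|
| oak | 0.20 M | 0.19 M | the very flask that is asked about, followed so far |  |
| ash | 0.40 M | 0.19 M | run made earlier |  |
| flask | 0.20 M | 0.190 M |  | 30 h |

| oak: time / h | oak: J / % | ash: time / h | ash: J / % |
|---|---|---|---|
| 1.33 | 11 | 0.500 | 2 |
| 2.50 | 20 | 1.50 | 12 |
| 5.00 | 37 | 3.00 | 19 |
| 10.0 | 45 | 4.00 | 23 |
| 20.0 | 50 | 6.00 | 22 |

(scatter of a reading: 2 percentage points)

- Saturday's: change nothing and wait 15 h more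
- Sunday's: at 30 h add D, 100% of the amount charged, then wait 15 h
- Wednesday's: at 30 h add Z, 50.0% of the amount charged, then wait 15 h
- Tuesday's: at 30 h take out 90% of the E then present, then wait 15 h

* J, in percent of the Z first charged, at 30 h
* the remedy with the largest gain of J, or "none" below 2 percentage points (Saturday's / Sunday's / Wednesday's / Tuesday's / none)
* J present, in percent of the Z first charged, after Saturday's
* J present, in percent of the Z first charged, after Tuesday's

- additions leave the volume as it is
- candidate steps: Z + D -> G + E; G -> J; G -> X

With the two partners of the first step charged nearly equal, its rate goes as the square of what is left, and such a decay has no fixed half-life. Each halving takes as long as the time before it, so the gap to the end falls as one over the time. The last oak reading stands at twice the time of the one before, so the gap there is the step between them: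

J∞ = 50% + (50% − 45%) = 55.0%

Each D spent makes one G, and in the oak flask D is the smaller charge, so, taking D as spent at J∞, the share s of spent D that ends as J, the selectivity, follows from J∞ and the ratio above:

s = J∞ · Z charged / D charged = 57.9%

This is a reading, and the extrapolation enlarges the scatter of 2 percentage points. The last ash reading of 22%, taken as that run's end, gives 46.3%, but oak's last reading already needs 52.6%, so the oak value is kept.

My reckoning for oak:

at 30 h: J = 51.7%

after 15 h more: J = 52.8%

Waiting gains 1.1 points, less than the 2 points that counts. E is a reactant in none of the candidate steps, so taking it out reckons the same as waiting. Adding Z leaves the ceiling at J∞, while adding D makes Z the limiting reagent and lifts the ceiling to s of the Z charged, so the next move is to charge D.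

The forecast gives 52% now, 54% after Saturday's and 54% after Tuesday's, and picks Sunday's: “Adding D consumes nearly all remaining Z”.

The simulation gives 52.5%, 53.6% and 53.6%, and its choice is Sunday's, with a gain of 5.2 points against 2.3 points for Wednesday's.

    Z + D → G + E (k = 7.30 × 10⁻⁴ M⁻¹ s⁻¹)
    G → J (k = 1.50 × 10⁻⁴ s⁻¹)
    G → X (k = 1.10 × 10⁻⁴ s⁻¹)

Spent D appears as E, so s applied to the 0.182 M of E at 30.0 h gives J at 52.8% of the Z charged. The share stands below one because of the step from G to X: the same run without that step gives 90.8% of J in place of 52.5%.

A neighbour of the oak flask, charged with 0.048 M of D, has D as its limiting reagent at 0.240 equiv, so s gives 13.9%. The computed J there is 13.8%, with 76.0% of the Z still free.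

The data stem from a simulated flask for an exercise, and the scatter is random.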